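Time first: in the amber run the target grows on a nearly straight line, so we carry the line rate, the target made per hour as a share of the starting material charged, 0.0776 /h, a reading with the scatter of its data.

all flasks: free catalyst 0.05 mol%
- amber: starting material 0.050 M; second substrate 1 equiv; reagent 1.5 equiv; run made earlier
- grey: starting material 0.050 M; second substrate 2 equiv; reagent 1.5 equiv; run made earlier
- midnight: starting material 0.050 M; second substrate 1.00 equiv (fed, over 2.00 h); reagent 1.50 equiv; a stirred flask in which second substrate is dosed at a steady rate over 2.00 h without added volume, worked up at 2.5 h; time 2.5 h
- winter: starting material 0.050 M; second substrate 1.00 equiv; reagent 1.50 equiv; a single well-mixed tank run continuously and read at steady state, 2.5 h in it on average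
- dawn: starting material 0.050 M (fed, over 2.00 h); second substrate 1.00 equiv; reagent 1.50 equiv; a stirred flask in which starting material is dosed at a steady rate over 2.00 h without added volume, worked up at 2.5 h; time 2.5 h
- spring: starting material 0.050 M; second substrate 1.00 equiv; reagent 1.50 equiv; a closed flask charged with all of it at once and left for 2.5 h; time 2.5 h

amber run (percent of the starting material charged)

| time / h | target / % | starting material / % |
|---|---|---|
| 0.333 | 3.0 | 96.4 |
| 0.833 | 6.9 | 93.2 |
| 1.50 | 12.0 | 86.4 |
| 2.50 | 19.4 | 79.5 |

grey run (percent of the starting material charged)

| time / min | target / % | starting material / % |
|---|---|---|
| 8.00 | 1.4 | 99.7 |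
| 15.0 | 2.5 | 98.2 |
| 25.0 | 3.9 | 96.9 |
| 30.0 | 4.9 | 96.0 |

(each reading ± 0.5 percentage points)

- the stated concentrations are those of everything mixed, before any reaction; amounts are the same in each set-up
- the analysis behind the earlier runs scatters by 0.5 percentage points, standard deviation
- the feed brings no volume worth counting
- the earlier runs were made in a closed, stirred flask

- the set-up with the highest amount of target at the outlet or at the end, in percent of the starting material put in ("none" if the first two lie within 2 percentage points) (midnight / winter / dawn / spring / none)
- amount of target at the outlet or at the end, in percent of the starting material put in, midnight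
- amount of target at the outlet or at the end, in percent of the starting material put in, winter
- amount of target at the outlet or at the end, in percent of the starting material put in, dawn
- amount of target at the outlet or at the end, in percent of the starting material put in, spring

1. Time. The amber slope reads 0.0828 /h up to 0.833 h and 0.0740 /h from 1.50 h to 2.50 h. With a scatter of 0.5 percentage points per reading, this bend leaves the order in [starting material] open.

2. Second substrate. First order in [second substrate] means a factor of 2 between amber and grey, but the grey run reads 0.0980 /h, a factor of 1.26. So we expect dosing it in midnight to cost little, and we keep the line rate there: 19.4%. Spring repeats amber.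

3. Starting material. In dawn the feed delivers 0.500 /h, faster than the line rate. We bet on zero order in [starting material], which the readings do not prove. Dawn then also gives 19.4%.

4. Tank. Winter holds its contents 2.5 h on average, so the line rate gives 19.4% again, and we name no best set-up.

The forecast gave 16.3% for midnight, 17.9% for winter, 12.4% for dawn and 19.5% for spring, with best none. On dawn it differs from our reckoning: “the average starting-material level is low, and the rate is first order in it”.

The flasks give 20.8% for midnight, 19.2% for winter, 19.0% for dawn and 20.6% for spring, with best none; the forecast and dawn part by 6.6 points.

    second substrate + free catalyst ⇌ catalyst intermediate B (K = 8.80 /M, k = 19.0 /M/s)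
    reagent + catalyst intermediate B → free catalyst + second product (k = 4.10 /M/s)
    starting material + free catalyst ⇌ catalyst intermediate A (K = 54.0 /M, k = 1400 /M/s)
    2 catalyst intermediate A ⇌ resting dimer, settled at all times (K = 2.40 × 10⁶ /M)
    reagent + catalyst intermediate A → free catalyst + target (k = 7.80 /M/s)

Catalyst intermediate A stood at 8.47% in dawn and 8.46% in spring at 2.50 h, while the resting dimer, the resting state of the catalyst, held 86.1% in dawn. The line rate over the dawn feed gives 15.5%, and dawn held 15.2% of target at 2.00 h. Scaled by reagent from 1.50 equiv to 6.00 equiv in the same flask as dawn, the line rate gives 77.6%, and that neighbour flask gave 72.6%.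

The data are simulated with made-up constants, noise included.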